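**Retrosynthetic overview**
1. Target 13 is traced back to its bis(methoxymethyl) ether 11, with the acetals on the C4' and C4 oxygens removed last.
2. 11 is disconnected at the two aryl–CH2 bonds on C3' and C5' of ring A: twofold Stille coupling of diiodochalcone 8 with prenylstannane 9.
3. 8 is disconnected at the enone C=C: Claisen–Schmidt condensation of diiodoacetophenone 4 with aldehyde 6.
4. 4 comes from 2',4'-dihydroxyacetophenone 1 by iodination at C3 and C5, then etherification of the C4 oxygen. No ring is formed; both benzene rings are bought.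
5. Feature the plan rests on: the two prenyl CH2 carbons sit on C3' and C5' of ring A, the two carbons ortho to the C4' oxygen (C3' also ortho to the C2' hydroxyl, both meta to the acyl-bearing C1'). These are exactly the carbons at which a 2,4-dihydroxyaryl ketone takes up iodine.

Key step: step 5

Assumption: stannane 9 and chloromethyl methyl ether are taken as catalogue reagents. In each twofold step the first event is assumed to occur at the site named for the intermediate; either order leads to the same product.

**Step 1**
Reactants: 1 2',4'-dihydroxyacetophenone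
Product: 3 1-(2,4-dihydroxy-3,5-diiodophenyl)ethanone, via 3'-iodo-2',4'-dihydroxyacetophenone 2 (not isolated)
Conditions: I2 (0.85 equiv), HIO3 (0.45 equiv), EtOH/H2O, 35–40 °C; aq. Na2S2O3 wash
Reagents that add atoms: iodine, II; iodic acid, OI(=O)=O
Why: Electrophilic aromatic iodination in which iodic acid reoxidises the iodide formed, so all iodine is used; C3 and C5 are each ortho or para to both hydroxyls and meta to the acetyl group, so all three substituents direct to the same two carbons and C6 stays untouched.

**Step 2**
Reactants: 3 1-(2,4-dihydroxy-3,5-diiodophenyl)ethanone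
Product: 4 1-[2-hydroxy-3,5-diiodo-4-(methoxymethoxy)phenyl]ethanone
Conditions: MOMCl (1.1 equiv), K2CO3 (1.5 equiv), acetone, 0 °C to rt
Reagents that add atoms: chloromethyl methyl ether, COCCl
Why: Williamson-type O-alkylation; the C4 hydroxyl (para to the acetyl group, flanked by two iodines) is the more acidic and is ionised by K2CO3, whereas the C2 hydroxyl is held in a hydrogen bond to the ketone, so one equivalent of the reactive chloromethyl ether should give the mono-ether.

**Step 3**
Reactants: 5 4-hydroxybenzaldehyde
Product: 6 4-(methoxymethoxy)benzaldehyde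
Conditions: MOMCl (1.2 equiv), K2CO3 (2 equiv), acetone, 0 °C to rt
Reagents that add atoms: chloromethyl methyl ether, COCCl
Why: Williamson etherification of the phenoxide with the chloromethyl ether; the aldehyde is inert to K2CO3 in acetone.

**Step 4**
Reactants: 4 1-[2-hydroxy-3,5-diiodo-4-(methoxymethoxy)phenyl]ethanone; 6 4-(methoxymethoxy)benzaldehyde
Product: 8 (E)-1-[2-hydroxy-3,5-diiodo-4-(methoxymethoxy)phenyl]-3-[4-(methoxymethoxy)phenyl]prop-2-en-1-one, via racemic aldol adduct 7 (not isolated)
Conditions: KOH (aq. 50%, excess), EtOH, 0 °C to rt; then cold aq. citric acid to pH 5–6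
Reagents that add atoms: none
Why: Claisen–Schmidt (crossed aldol) condensation; the non-enolisable aldehyde 6 takes up the enolate of methyl ketone 4 and E1cB loss of water from aldol 7 should give the conjugated enone in its thermodynamically preferred E geometry, while the aryl iodides and the acetals are stable to hydroxide.

**Step 5**
Reactants: 8 (E)-1-[2-hydroxy-3,5-diiodo-4-(methoxymethoxy)phenyl]-3-[4-(methoxymethoxy)phenyl]prop-2-en-1-one; 9 tributyl(3-methylbut-2-enyl)stannane (3 equiv)
Product: 11 (E)-1-[2-hydroxy-4-(methoxymethoxy)-3,5-bis(3-methylbut-2-enyl)phenyl]-3-[4-(methoxymethoxy)phenyl]prop-2-en-1-one, via 3'-iodo-5'-prenyl chalcone 10 (not isolated)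
Conditions: Pd(PPh3)4 (10 mol %), degassed DMF, 90–100 °C, Ar; aq. KF work-up
Reagents that add atoms: none
Why: Zerovalent palladium released from Pd(PPh3)4 inserts into the C5'–I and then the C3'–I bond of ring A, the prenyl group passes from tin to the arylpalladium iodide, and reductive elimination from the aryl(prenyl)palladium species forms each aryl–CH2 bond and returns zerovalent palladium; the cycle runs twice, through monoiodide 10. The closest known reaction type is the Migita–Kosugi–Stille coupling of aryl iodides with allyl- and prenyltributylstannanes, which gives linear 3-methylbut-2-enyl arenes. No ring is closed and no stereocentre is created, and the E enone set in step 4 is not touched. The selectivity needed is bond formation at the CH2 terminus of the prenyl unit and not at its CMe2 terminus; it is secured because the aryl group is delivered to the unsubstituted end of the allylpalladium intermediate, a steric preference that is strongest at C3', which lies between the C2' hydroxyl and the C4' acetal oxygen. Complete twofold coupling should follow from the excess of 9 and from both halogens being iodides, and the neutral medium leaves the enone, the acetals and the hydrogen-bonded C2' hydroxyl alone.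

**Step 6**
Reactants: 11 (E)-1-[2-hydroxy-4-(methoxymethoxy)-3,5-bis(3-methylbut-2-enyl)phenyl]-3-[4-(methoxymethoxy)phenyl]prop-2-en-1-one
Product: 13 (E)-1-[2,4-dihydroxy-3,5-bis(3-methylbut-2-enyl)phenyl]-3-(4-hydroxyphenyl)prop-2-en-1-one, via 4'-mono-MOM chalcone 12 (not isolated)
Conditions: conc. HCl (cat.), MeOH, rt; NaHCO3 quench at full conversion
Reagents that add atoms: none
Why: Acid-catalysed acetal exchange in which each methoxymethyl group is passed to methanol and leaves as dimethoxymethane; dilute acid at room temperature should spare the trisubstituted prenyl alkenes (no chroman formation) and should not close the 2'-hydroxychalcone to the flavanone.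

**Compound list**
1 | 2',4'-dihydroxyacetophenone | CC(=O)c1ccc(O)cc1O | starting material
2 | 1-(2,4-dihydroxy-3-iodophenyl)ethanone | CC(=O)c1ccc(O)c(I)c1O | intermediate (not isolated)
3 | 1-(2,4-dihydroxy-3,5-diiodophenyl)ethanone | CC(=O)c1cc(I)c(O)c(I)c1O | intermediate
4 | 1-[2-hydroxy-3,5-diiodo-4-(methoxymethoxy)phenyl]ethanone | CC(=O)c1cc(I)c(OCOC)c(I)c1O | intermediate
5 | 4-hydroxybenzaldehyde | O=Cc1ccc(O)cc1 | starting material
6 | 4-(methoxymethoxy)benzaldehyde | COCOc1ccc(C=O)cc1 | intermediate
7 | racemic 3-hydroxy-1-[2-hydroxy-3,5-diiodo-4-(methoxymethoxy)phenyl]-3-[4-(methoxymethoxy)phenyl]propan-1-one | O=C(CC(O)c1ccc(OCOC)cc1)c1cc(I)c(OCOC)c(I)c1O | intermediate (not isolated)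
8 | (E)-1-[2-hydroxy-3,5-diiodo-4-(methoxymethoxy)phenyl]-3-[4-(methoxymethoxy)phenyl]prop-2-en-1-one | O=C(/C=C/c1ccc(OCOC)cc1)c1cc(I)c(OCOC)c(I)c1O | intermediate
9 | tributyl(3-methylbut-2-enyl)stannane | CC(C)=CC[Sn](CCCC)(CCCC)CCCC | starting material
10 | (E)-1-[2-hydroxy-3-iodo-4-(methoxymethoxy)-5-(3-methylbut-2-enyl)phenyl]-3-[4-(methoxymethoxy)phenyl]prop-2-en-1-one | O=C(/C=C/c1ccc(OCOC)cc1)c1cc(CC=C(C)C)c(OCOC)c(I)c1O | intermediate (not isolated)
11 | (E)-1-[2-hydroxy-4-(methoxymethoxy)-3,5-bis(3-methylbut-2-enyl)phenyl]-3-[4-(methoxymethoxy)phenyl]prop-2-en-1-one | COCOc1ccc(/C=C/C(=O)c2cc(CC=C(C)C)c(OCOC)c(CC=C(C)C)c2O)cc1 | intermediate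
12 | (E)-3-(4-hydroxyphenyl)-1-[2-hydroxy-4-(methoxymethoxy)-3,5-bis(3-methylbut-2-enyl)phenyl]prop-2-en-1-one | CC(C)=CCc1cc(C(=O)/C=C/c2ccc(O)cc2)c(O)c(CC=C(C)C)c1OCOC | intermediate (not isolated)
13 | (E)-1-[2,4-dihydroxy-3,5-bis(3-methylbut-2-enyl)phenyl]-3-(4-hydroxyphenyl)prop-2-en-1-one | CC(C)=CCc1cc(C(=O)/C=C/c2ccc(O)cc2)c(O)c(CC=C(C)C)c1O | target

**Step count**
Total steps: 6. Longest linear sequence: 5 (steps 1, 2, 4, 5, 6).

**Steps most likely to fail**

Step 5. The prenyl group may be transferred through its CMe2 terminus to give 1,1-dimethylallyl groups, or the crowded C3' iodide may be reduced or react incompletely, so that mixtures of regioisomers and mono-coupled material result. The fallback sets out from 4 and comes back at 11. 4 is coupled twice with allyltributylstannane (Pd(PPh3)4, DMF, 90 °C), where both allyl termini are the same and no regiochemical question arises, to give 1-[2-hydroxy-4-(methoxymethoxy)-3,5-di(prop-2-enyl)phenyl]ethanone F1. Cross-metathesis of F1 with excess 2-methyl-2-butene (second-generation Grubbs catalyst, (H2IMes)(PCy3)Cl2Ru=CHPh, CH2Cl2, rt to 40 °C) turns both allyl groups into prenyl groups and gives 1-[2-hydroxy-4-(methoxymethoxy)-3,5-bis(3-methylbut-2-enyl)phenyl]ethanone F2. The metathesis is placed before the enone is built so that the chalcone alkene is never exposed to the ruthenium carbene. Claisen–Schmidt condensation of F2 with 6 (KOH, EtOH, rt) then gives 11.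

Step 6. During acetal removal the acid may protonate the prenyl alkenes and let the neighbouring C2' or C4' hydroxyl add to give 2,2-dimethylchromans, or may promote oxa-Michael closure to the flavanone. The fallback sets out from 8 and comes back at 13. The acetals are removed before any prenyl group is present (HCl, MeOH, 40–50 °C) to give (E)-1-(2,4-dihydroxy-3,5-diiodophenyl)-3-(4-hydroxyphenyl)prop-2-en-1-one F3. Twofold Stille coupling of the unprotected triphenol F3 with 9 (4 equiv, to offset any protodestannylation by the acidic phenol; Pd(PPh3)4, DMF, 90 °C) then gives 13 directly, with no acid used after prenylation.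

Step 2. Etherification of 3 may be unselective (both hydroxyls alkylated) or sluggish, since the C4 phenoxide is weakly nucleophilic and hindered by two ortho iodines. The fallback sets out from 1 and comes back at 4. The order is inverted: 1 is etherified at the unhindered C4 oxygen (MOMCl, K2CO3, acetone) to give 1-[2-hydroxy-4-(methoxymethoxy)phenyl]ethanone F4. F4 is then iodinated twice under non-acidic conditions (N-iodosuccinimide, 2.2 equiv, DMF, rt to 40 °C) at C3 and C5, the carbons ortho and para to the free C2 hydroxyl and ortho to the acetal oxygen, to give 4.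

**Further compounds**
F1 | step 5 | 1-[2-hydroxy-4-(methoxymethoxy)-3,5-di(prop-2-enyl)phenyl]ethanone | CC(=O)c1cc(CC=C)c(OCOC)c(CC=C)c1O
F2 | step 5 | 1-[2-hydroxy-4-(methoxymethoxy)-3,5-bis(3-methylbut-2-enyl)phenyl]ethanone | CC(=O)c1cc(CC=C(C)C)c(OCOC)c(CC=C(C)C)c1O
F3 | step 6 | (E)-1-(2,4-dihydroxy-3,5-diiodophenyl)-3-(4-hydroxyphenyl)prop-2-en-1-one | O=C(/C=C/c1ccc(O)cc1)c1cc(I)c(O)c(I)c1O
F4 | step 2 | 1-[2-hydroxy-4-(methoxymethoxy)phenyl]ethanone | CC(=O)c1ccc(OCOC)cc1O
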